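**The vessel.** The closed, stirred vessel stayed as it was for the next series: I left Qa at 0.15 mM, changed the charge of Qb, and set the end at 12 min.

| flask | Qb | Qa | remark | time |
|---|---|---|---|---|
| south | 0.30 M | 0.15 mM | run made earlier |  |
| east | 1.2 M | 0.15 mM | run made earlier |  |
| beta | 0.20 M | 0.15 mM |  | 12 min |
| delta | 0.40 M | 0.15 mM |  | 12 min |
| zeta | 0.80 M | 0.15 mM |  | 12 min |

| run | time / min | Qc / % | Qb / % |
|---|---|---|---|
| south | 0.667 | 15.9 | 57.2 |
| south | 1.00 | 23.4 | 51.9 |
| south | 2.00 | 37.3 | 42.7 |
| south | 3.00 | 47.5 | 35.7 |
| south | 5.00 | 59.8 | 28.3 |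
| south | 8.00 | 68.8 | 20.8 |
| east | 1.33 | 18.0 | 56.1 |
| east | 3.00 | 39.6 | 41.0 |
| east | 4.00 | 52.9 | 33.5 |
| east | 6.00 | 70.9 | 19.4 |
| east | 8.00 | 81.8 | 12.6 |

(each reading ± 0.5 percentage points)

- a reading or a percentage of Qc counts all its forms, free or not
- the concentration of Qc that is asked is that of its free form alone
- "hardly changes" means that all values lie within two and a half points (for a concentration: within two and a half percent of the largest)

**The gap.** The readings of Qb and Qc did not sum to the whole charge. In the south run at 2.00 min the gap was 0.0600 M, far more than the 0.15 mM of Qa, so I read it as a side pool in fast equilibrium with Qb (a pre-equilibrium). Gap over Qb read 0.468 there and 0.473 in the east run at 3.00 min. Pooled, these gave 0.471, the shortfall ratio: the part of the charge missing from Qb and Qc, divided by the part read as Qb.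

**The rule.** I froze that ratio, which made counted Qc the whole charge less the share of Qb multiplied by one plus the ratio. For the east run at 8.00 min this gave 81.5%, and the reading was 81.8%. The rule gave me no row of my own before the end value of Qb was in hand, and it speaks of Qc in all its forms, while the question concerns the free form. So I decided to watch Qb at the end and to read free Qc apart from the count.

* [Qc] (only what is free in solution) at the end for beta, delta, zeta, in this order
* the shape of the row from first to last (falls all the way / hardly changes / falls, then rises / rises, then falls / rises all the way)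

**The forecast.** The forecast took the shortfall as about 0.47 times Qb and gave 0.134 M, 0.324 M and 0.708 M, a row that rises all the way, adding that “any other sequestration remains unproven”.

**Free Qc.** Beta, delta and zeta gave 0.0848 M, 0.0856 M and 0.0874 M of free [Qc], a row that rises all the way.

    Qb + Qa → Qc + Qa, rate k1*[Qb]^2.5*[Qa]/(1 + ([Qb]/Kh1)^2.5) (0.220 M, k = 830 M⁻²·⁵ s⁻¹)
    Qb ⇌ Qd (K = 0.450, k = 0.0350 s⁻¹)
    Qe ⇌ Qc, rate k3*(cs3 - [Qc]) while solid is left; crystals form when [Qc] > cs3 (solubility = 0.0830 M, k = 0.0310 s⁻¹)

**Balance again.** With the ratio at 0.471, the 22.3% of Qb in beta at 12.0 min gives 67.2% of the charge as counted Qc, and beta held 67.6%, with 25.2% of the charge standing as the crystals Qe. In zeta at 12.0 min, the 7.98% of Qb gives 88.3% of the charge, and zeta held 88.4%, with 77.4% of the charge standing as Qe.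

All runs were computed from invented constants.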